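All runs are simulated with made-up constants; scatter was added.

A flask cannot make more product than it has reagent for, since the suspected step spends one reagent on each starting material.

| flask | starting material | reagent | temperature | remark | time |
|---|---|---|---|---|---|
| north | 19 mM | 23.8 mM | −10 °C | run made earlier |  |
| north-east | 48 mM | 23.8 mM | 10 °C | run made earlier |  |
| south | 73 mM | 23.8 mM | −10 °C | run made earlier |  |
| east | 25 mM | 13 mM | 10 °C | run made earlier |  |
| green | 100 mM | 6.00 mM | 25 °C |  | 4.0 h |
| amber | 40 mM | 50.0 mM | 25 °C |  | 4.0 h |
| blue | 25 mM | 40.0 mM | −5 °C |  | 4.0 h |
| red | 25 mM | 23.8 mM | 25 °C |  | 4.0 h |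

- north (time / h: product / %): 1.33: 3; 3.00: 1; 8.00: 9; 15.0: 19
- north-east (time / h: product / %): 0.667: 6; 2.00: 18; 4.00: 31; 6.00: 35
- south (time / h: product / %): 4.00: 0; 8.00: 6; 12.0: 7; 15.0: 8
- east (time / h: product / %): 1.33: 16; 3.00: 27; 4.00: 32; 6.00: 39

(each reading ± 1.5 percentage points)

- product is meant together with its idle adduct
- what was read earlier has a scatter of 1.5 percentage points, one standard deviation
- on the list of suspects stand: starting material + reagent -> product; reagent + product <-> idle adduct

- the flasks put in order of amount of product, in percent of the starting material charged, best first, at 4.0 h (green / amber / blue / red)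
- the same order at 30 h (green / amber / blue / red)
- the amount of product, in percent of the starting material charged of the flask you put first, at 4.0 h
- the amount of product, in percent of the starting material charged of the flask you put last, at 4.0 h

We carry the ceiling, the charged ratio c(reagent)/c(starting material) read as a percentage of product, with 1 equivalent as the zero of the scale. Below that zero, reagent is the limiting reagent; above it, the ceiling is 100 %. Green's ceiling is 6.00 % and red's is 95.2 %, while amber and blue stand at 1.25 and 1.60 equivalents.

The east run, at 39 % after 6.00 h, is still below its ceiling of 52.0 %, so that run does not test the rule. Its first reading gives about 3.01 mM h⁻¹ at 10 °C. If green kept that pace, taken over from the east run's other charges, its 6.00 mM of reagent lasts 2.00 h, less than 4.0 h, and green is warmer, so we expect green at its ceiling. We expect blue below its ceiling, since the north run, with other charges and colder at −10 °C against −5 °C, took 15.0 h, longer than 4.0 h, to read 19 %.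

The forecast gives amber > red > blue > green at 4.0 h and amber > red > blue > green at 30 h, with 88 % for amber and 6 % for green, which it calls “reagent-limited, capped at 6% and reached quickly”.

The flasks give amber > red > blue > green at 4.0 h and amber > red > blue > green at 30 h, with 99.3 % for amber and 6.00 % for green. The forecast's orders stand, and its top is 11 percentage points low.

    starting material + reagent → product, rate k1*[starting material]^0.5*[reagent]^0.5 (k = 1.13 h⁻¹, Ea = 86.0 kJ mol⁻¹)
    reagent + product ⇌ idle adduct, settled at all times (K = 134 M⁻¹, ΔH = −36.0 kJ mol⁻¹)
    (constants at 25 °C)

Green has come to rest at its ceiling of 6.00 %: its reagent stands at 0 % at 4.00 h, and at 40.0 h it still reads 6.00 %, with 94.0 % of its starting material unbound. Amber goes from 99.3 % to 100 % at 40.0 h, and red reads 95.2 % at 30 h against its ceiling of 95.2 %. Blue still moves, from 11.1 % at 4.00 h to 66.0 % at 40.0 h.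

For the neighbour of amber charged with 30 mM of reagent, the ceiling falls to 75.0 %. That flask gives 74.9 % at 4.00 h, with 0.025 % of its charged reagent still there unbound.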